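Ring A is not brought in as a phloroglucinol. It is grown onto a preformed 3-methoxy-2-aryl-4-pyranone (rings C and B) by a Moore rearrangement, so the route rests on disconnecting C4a–C5, with C8–C8a made beforehand by an organolithium addition. The step exploits the substitution around the C4a=C8a bond of ring A: free hydroxyl at C5, hydrogen at C6, oxygen at C7 and a methyl ether at C8. In one heating it closes ring A and releases the 5-OH, with all four positions already told apart. The precursor is a 3-allyloxy-4-methoxycyclobut-2-enone whose C4 is bonded to pyranone C6; ring B already carries the prenyl ether.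

Key step: step 9

Remark: ring positions carry flavone numbers; in the free pyranone 10 (O1, C2 aryl, C3 OMe, C4 carbonyl, C5–H, C6–H) C6 becomes flavone C8a and C5 becomes flavone C4a; all chiral intermediates are racemic and the target is achiral.

Step 1
Reactants: 1 4-bromophenol; 2 prenyl bromide
Product: 3 1-bromo-4-(3-methylbut-2-enyloxy)benzene
Conditions: K2CO3, acetone, reflux
Reagents that add atoms: none
Why: Williamson ether synthesis, in which the phenoxide is O-alkylated by the primary allylic bromide under carbonate conditions that leave the aryl bromide untouched.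

Step 2
Reactants: 3 1-bromo-4-(3-methylbut-2-enyloxy)benzene; 4 N,2-dimethoxy-N-methylacetamide
Product: 6 2-methoxy-1-[4-(3-methylbut-2-enyloxy)phenyl]ethanone, via aryllithium 5 (not isolated)
Conditions: n-BuLi, THF, −78 °C; then 4, −78 → 0 °C; aq. NH4Cl
Reagents that add atoms: none
Why: Bromine–lithium exchange at −78 °C is faster than any attack on the prenyl ether, and the aryllithium acylates the amide through a chelated tetrahedral adduct that cannot add a second time (Weinreb ketone synthesis).

Step 3
Reactants: 6 2-methoxy-1-[4-(3-methylbut-2-enyloxy)phenyl]ethanone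
Product: 8 2-methoxy-1-[4-(3-methylbut-2-enyloxy)phenyl]butane-1,3-dione (racemic), via lithium enolate 7 (not isolated)
Conditions: LiN(iPr)2 (2.1 equiv), THF, −78 °C; 1-acetylbenzotriazole, −78 → 0 °C; aq. NH4Cl
Reagents that add atoms: 1-acetylbenzotriazole, CC(=O)n1nnc2ccccc12
Why: C-Acylation of the chelated lithium enolate by an N-acylbenzotriazole (a crossed Claisen condensation) should give the 1,3-diketone without O-acylation, the second equivalent of base taking up the more acidic product.

Step 4
Reactants: 8 2-methoxy-1-[4-(3-methylbut-2-enyloxy)phenyl]butane-1,3-dione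
Product: 10 3-methoxy-2-[4-(3-methylbut-2-enyloxy)phenyl]-4H-pyran-4-one, via enaminone 9 (not isolated)
Conditions: Me2NCH(OMe)2, toluene, 80 °C; then AcOH, 60 °C
Reagents that add atoms: N,N-dimethylformamide dimethyl acetal, CN(C)C(OC)OC
Why: With the central carbon blocked by methoxy the amide acetal can condense only at the acetyl methyl group, and the enaminone then closes by addition–elimination of the aryl ketone enol oxygen with loss of dimethylamine (enaminone route to 4-pyranones).

Step 5
Reactants: 11 squaric acid; 12 allyl alcohol
Product: 13 3,4-bis(allyloxy)cyclobut-3-ene-1,2-dione (diallyl squarate)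
Conditions: allyl alcohol (excess, at least 2 equiv), toluene, reflux, Dean–Stark trap
Reagents that add atoms: allyl alcohol (the second molecule, which esterifies the second hydroxyl group), C=CCO
Why: Self-catalysed Fischer-type esterification of the strongly acidic vinylogous diacid, in which each of the two hydroxyl groups takes up one molecule of allyl alcohol and two molecules of water are removed azeotropically, is the standard entry to dialkyl squarates.

Step 6
Reactants: 13 3,4-bis(allyloxy)cyclobut-3-ene-1,2-dione
Product: 15 3-(allyloxy)cyclobut-3-ene-1,2-dione, via hydroxycyclobutenone 14 (not isolated)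
Conditions: LiAlH(OtBu)3, THF, −78 → −20 °C; aq. work-up; then conc. aq. HCl (cat.), CH2Cl2, rt
Reagents that add atoms: water, O
Why: The bulky hydride adds once to a squarate carbonyl (1,2-reduction), and acid then ionises the carbinol to an alkoxy-stabilised allyl cation that water captures at its far end, the resulting hemiketal expelling allyl alcohol, a 1,3-carbonyl transposition that places the ring C–H next to the vinylogous ester carbonyl.

Step 7
Reactants: 10 3-methoxy-2-[4-(3-methylbut-2-enyloxy)phenyl]-4H-pyran-4-one; 15 3-(allyloxy)cyclobut-3-ene-1,2-dione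
Product: 17 3-(allyloxy)-4-hydroxy-4-{5-methoxy-4-oxo-6-[4-(3-methylbut-2-enyloxy)phenyl]-4H-pyran-2-yl}cyclobut-2-en-1-one (racemic), via lithiopyranone 16 (not isolated)
Conditions: lithium 2,2,6,6-tetramethylpiperidide (LiTMP, from 2,2,6,6-tetramethylpiperidine and n-BuLi), THF, −78 °C; then 15, −78 °C; aq. NH4Cl
Reagents that add atoms: none
Why: Deprotonative lithiation by the hindered amide at the sp2 C–H next to the ring oxygen (C6, as in the C2 lithiation of chromones) is followed by 1,2-addition to the ketone-like carbonyl of the dione, the one flanked by the alkoxy-bearing carbon and not deactivated as a vinylogous ester; the new carbinol centre forms as a racemate and is erased in step 9.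

Step 8
Reactants: 17 3-(allyloxy)-4-hydroxy-4-{5-methoxy-4-oxo-6-[4-(3-methylbut-2-enyloxy)phenyl]-4H-pyran-2-yl}cyclobut-2-en-1-one
Product: 18 3-(allyloxy)-4-methoxy-4-{5-methoxy-4-oxo-6-[4-(3-methylbut-2-enyloxy)phenyl]-4H-pyran-2-yl}cyclobut-2-en-1-one (racemic)
Conditions: MeI, Ag2O, MeCN, rt, dark
Reagents that add atoms: iodomethane, CI
Why: Purdie methylation caps the tertiary alcohol under neutral conditions and is preferred to trapping the lithium alkoxide with a methyl triflate, because a hard triflate would alkylate the pyranone carbonyl oxygen irreversibly whereas a methoxypyrylium iodide reverts to pyranone and MeI.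

Step 9
Reactants: 18 3-(allyloxy)-4-methoxy-4-{5-methoxy-4-oxo-6-[4-(3-methylbut-2-enyloxy)phenyl]-4H-pyran-2-yl}cyclobut-2-en-1-one
Product: 21 7-(allyloxy)-5-hydroxy-3,8-dimethoxy-2-[4-(3-methylbut-2-enyloxy)phenyl]-4H-chromen-4-one, via dienylketene 19 (not isolated), via dienone tautomer 20 (not isolated)
Conditions: degassed toluene (0.01 M), 110 °C, Ar
Reagents that add atoms: none
Why: Heating should open the cyclobutenone by four-electron conrotatory cleavage of the C1–C4 bond, the donor methoxy group at C4 turning outward and the pyranonyl group therefore inward, to give the (Z)-dienylketene 19. A thermal six-electron disrotatory electrocyclisation (formally a 6-endo closure through the triene, with no ionic intermediate) then joins the electrophilic ketene carbon to the nucleophilic pyranone C5, creating the C4a–C5 bond and ring A as dienone 20, which enolises at once to the chelated 5-phenol. The closest known reaction type is the Moore rearrangement of 4-alkenyl- and 4-aryl-4-alkoxycyclobutenones to hydroquinone monoethers, the 4-oxopyranyl group being simply a new alkenyl partner. No stereocentre is created, since the carbinol centre of 18 is destroyed in the ring opening and C4a of 20 is lost on aromatisation. Regiochemistry is constitutional, because the only carbon neighbour of the attachment point is C5 and the substituent order (ketene carbon to C5-OH, CH to C6, allyloxy carbon to C7, methoxy carbon to C8) was fixed in step 7. The selectivity needed is kinetic, ring closure ahead of ketene [2+2] addition to the allyl alkene, [3,3] shift of the allyl vinylogous ester or ketene dimerisation, and it is secured by the outward preference of the methoxy group, the matched polarity of the closing termini, high dilution and a temperature no higher than 110 °C.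

Step 10
Reactants: 21 7-(allyloxy)-5-hydroxy-3,8-dimethoxy-2-[4-(3-methylbut-2-enyloxy)phenyl]-4H-chromen-4-one
Product: 22 5,7-dihydroxy-3,8-dimethoxy-2-[4-(3-methylbut-2-enyloxy)phenyl]-4H-chromen-4-one
Conditions: Pd(PPh3)4 (5 mol %), morpholine, THF, rt
Reagents that add atoms: none
Why: Tsuji–Trost deallylation, in which zerovalent palladium ionises the unsubstituted allyl ether of the vinylogously acidic 7-oxygen to a π-allyl complex that morpholine intercepts, while the trisubstituted prenyl ether binds and ionises far more slowly and the methyl ethers and the chelated 5-OH are inert.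

Compound list
1 | 4-bromophenol | Oc1ccc(Br)cc1 | starting material
2 | prenyl bromide (1-bromo-3-methylbut-2-ene) | CC(C)=CCBr | starting material
3 | 1-bromo-4-(3-methylbut-2-enyloxy)benzene | CC(C)=CCOc1ccc(Br)cc1 | intermediate
4 | N,2-dimethoxy-N-methylacetamide | COCC(=O)N(C)OC | starting material
5 | [4-(3-methylbut-2-enyloxy)phenyl]lithium (formed in the flask) | [Li]c1ccc(OCC=C(C)C)cc1 | intermediate
6 | 2-methoxy-1-[4-(3-methylbut-2-enyloxy)phenyl]ethanone | COCC(=O)c1ccc(OCC=C(C)C)cc1 | intermediate
7 | lithium (Z)-2-methoxy-1-[4-(3-methylbut-2-enyloxy)phenyl]ethenolate (formed in the flask) | [Li]O/C(=C\OC)c1ccc(OCC=C(C)C)cc1 | intermediate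
8 | 2-methoxy-1-[4-(3-methylbut-2-enyloxy)phenyl]butane-1,3-dione (racemic, configurationally labile) | CC(=O)C(OC)C(=O)c1ccc(OCC=C(C)C)cc1 | intermediate
9 | (E)-5-(dimethylamino)-2-methoxy-1-[4-(3-methylbut-2-enyloxy)phenyl]pent-4-ene-1,3-dione (racemic; formed in the flask) | CN(C)/C=C/C(=O)C(OC)C(=O)c1ccc(OCC=C(C)C)cc1 | intermediate
10 | 3-methoxy-2-[4-(3-methylbut-2-enyloxy)phenyl]-4H-pyran-4-one | COc1c(-c2ccc(OCC=C(C)C)cc2)occc1=O | intermediate
11 | squaric acid | OC1=C(O)C(=O)C1=O | starting material
12 | allyl alcohol | C=CCO | starting material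
13 | 3,4-bis(allyloxy)cyclobut-3-ene-1,2-dione (diallyl squarate) | C=CCOC1=C(OCC=C)C(=O)C1=O | intermediate
14 | 2,3-bis(allyloxy)-4-hydroxycyclobut-2-en-1-one (racemic; carried on crude) | O=C1C(OCC=C)=C(OCC=C)C1O | intermediate
15 | 3-(allyloxy)cyclobut-3-ene-1,2-dione | O=C1C=C(OCC=C)C1=O | intermediate
16 | {5-methoxy-4-oxo-6-[4-(3-methylbut-2-enyloxy)phenyl]-4H-pyran-2-yl}lithium (formed in the flask) | [Li]c1cc(=O)c(OC)c(-c2ccc(OCC=C(C)C)cc2)o1 | intermediate
17 | 3-(allyloxy)-4-hydroxy-4-{5-methoxy-4-oxo-6-[4-(3-methylbut-2-enyloxy)phenyl]-4H-pyran-2-yl}cyclobut-2-en-1-one (racemic) | O=C1C=C(OCC=C)C1(O)c1cc(=O)c(OC)c(-c2ccc(OCC=C(C)C)cc2)o1 | intermediate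
18 | 3-(allyloxy)-4-methoxy-4-{5-methoxy-4-oxo-6-[4-(3-methylbut-2-enyloxy)phenyl]-4H-pyran-2-yl}cyclobut-2-en-1-one (racemic) | O=C1C=C(OCC=C)C1(OC)c1cc(=O)c(OC)c(-c2ccc(OCC=C(C)C)cc2)o1 | intermediate
19 | (3Z)-3-(allyloxy)-4-methoxy-4-{5-methoxy-4-oxo-6-[4-(3-methylbut-2-enyloxy)phenyl]-4H-pyran-2-yl}buta-1,3-dien-1-one (formed in the flask) | O=C=C/C(OCC=C)=C(OC)\c1cc(=O)c(OC)c(-c2ccc(OCC=C(C)C)cc2)o1 | intermediate
20 | 7-(allyloxy)-3,8-dimethoxy-2-[4-(3-methylbut-2-enyloxy)phenyl]-4aH-chromene-4,5-dione (racemic at C4a; formed in the flask) | O=C1C=C(OCC=C)C(OC)=C2OC(-c3ccc(OCC=C(C)C)cc3)=C(OC)C(=O)C12 | intermediate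
21 | 7-(allyloxy)-5-hydroxy-3,8-dimethoxy-2-[4-(3-methylbut-2-enyloxy)phenyl]-4H-chromen-4-one | COc1c(-c2ccc(OCC=C(C)C)cc2)oc2c(OC)c(OCC=C)cc(O)c2c1=O | intermediate
22 | 5,7-dihydroxy-3,8-dimethoxy-2-[4-(3-methylbut-2-enyloxy)phenyl]-4H-chromen-4-one (5,7-dihydroxy-3,8-dimethoxy-4'-prenyloxyflavone; achiral) | COc1c(-c2ccc(OCC=C(C)C)cc2)oc2c(OC)c(O)cc(O)c2c1=O | target

Total step count: 10.
Longest linear sequence: 8 steps (1, 2, 3, 4, 7, 8, 9, 10, from 4-bromophenol); the squarate branch (steps 5 and 6) joins at step 7.

Steps most likely to fail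

Step 9. The dienylketene may be diverted before it closes, by [2+2] addition to the allyl alkene or by bimolecular trapping. Alternatively, ring opening of the methyl-capped carbinol may need a temperature at which the allyl vinylogous ester begins to rearrange. The fallback sets out from 17 and uses the free carbinol, the best-documented substrate class for this ring expansion. Thermolysis of 17 in degassed toluene at 100–110 °C under argon should give the hydroquinone 7-(allyloxy)-5,8-dihydroxy-3-methoxy-2-[4-(3-methylbut-2-enyloxy)phenyl]-4H-chromen-4-one F1. Without exposure to air, F1 is mono-methylated at the unchelated 8-OH (MeI, 1.1 equiv, K2CO3, acetone, rt). The 5-OH is held by its hydrogen bond to the C4 carbonyl and should stay free, so the sequence comes back to the route at 21.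

Step 7. Amide base carried along with the lithio species may consume the dione, proton transfer may replace 1,2-addition, and the basic lithio species may add to unmetalated pyranone while the electrophile is introduced. The fallback sets out from 10 and separates metalation from addition. Species 16 is generated as before and poured at once into I2 in THF at −78 °C, which should give 6-iodo-3-methoxy-2-[4-(3-methylbut-2-enyloxy)phenyl]-4H-pyran-4-one F2. After purification, iodine–magnesium exchange with i-PrMgCl·LiCl (THF, −40 °C) should give the amine-free and less basic chloro{5-methoxy-4-oxo-6-[4-(3-methylbut-2-enyloxy)phenyl]-4H-pyran-2-yl}magnesium F3. F3 is added to 15 at −40 °C and quenched with aq. NH4Cl, coming back to the route at 17.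

Step 4. Liberated dimethylamine or methanol may cleave the α-methoxy diketone by retro-Claisen reaction, and the amide acetal may O-methylate its enol, before the methyl group condenses. The fallback sets out from 8 and replaces the amide acetal by a carbanion acylation. LiN(iPr)2 (2.2 equiv, THF, −78 → 0 °C) forms the 2,4-dianion, which is C-formylated at its terminal carbon with ethyl formate at −78 °C. Buffered work-up should give 4-methoxy-3,5-dioxo-5-[4-(3-methylbut-2-enyloxy)phenyl]pentanal F4. Cyclodehydration in AcOH at rt to 40 °C comes back to the route at 10.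

Further compounds
F1 | step 9 | 7-(allyloxy)-5,8-dihydroxy-3-methoxy-2-[4-(3-methylbut-2-enyloxy)phenyl]-4H-chromen-4-one | COc1c(-c2ccc(OCC=C(C)C)cc2)oc2c(O)c(OCC=C)cc(O)c2c1=O
F2 | step 7 | 6-iodo-3-methoxy-2-[4-(3-methylbut-2-enyloxy)phenyl]-4H-pyran-4-one | COc1c(-c2ccc(OCC=C(C)C)cc2)oc(I)cc1=O
F3 | step 7 | chloro{5-methoxy-4-oxo-6-[4-(3-methylbut-2-enyloxy)phenyl]-4H-pyran-2-yl}magnesium (as its LiCl complex) | Cl[Mg]c1cc(=O)c(OC)c(-c2ccc(OCC=C(C)C)cc2)o1
F4 | step 4 | 4-methoxy-3,5-dioxo-5-[4-(3-methylbut-2-enyloxy)phenyl]pentanal (racemic; largely as enol tautomers) | COC(C(=O)CC=O)C(=O)c1ccc(OCC=C(C)C)cc1
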